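**Retrosynthetic overview**
- Target ⇐ O-benzyl keto alcohol ⇐ trans ester (redox adjustment), itself from the cis ester by C3 epimerisation.
- Key disconnection (C2–C3, both stereocentres at once): enantioselective intramolecular rhodium-carbene C–H insertion of an aryl diazoacetate into its ArCH2–O group. This replaces the customary biomimetic oxidative phenol/propenylphenol coupling.
- Aryl diazoacetate ⇐ Pd-catalysed coupling of an aryl iodide with ethyl diazoacetate; aryl iodide ⇐ Mitsunobu union of 5-iodoacetovanillone (ring A, acetyl already in place) with O-benzyl syringyl alcohol (ring C).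
- Ring order: rings A and C are bought as arenes; the dihydrofuran ring B is the only ring made, in the key step.

Assumption: the target is the trans-(2S,3R) isomer, and the sense of induction in step 6 is taken from closely related 2-(benzyloxy)aryl diazoacetates, where the (S)-phthalimido-tert-leucinate dirhodium catalyst gives the 2R series; the (R)-catalyst is therefore used.

**Step 1**
Reactants: 1 syringaldehyde (4-hydroxy-3,5-dimethoxybenzaldehyde)
Product: 2 4-(benzyloxy)-3,5-dimethoxybenzaldehyde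
Conditions: BnBr (1.1 equiv), K2CO3 (1.5 equiv), DMF, 60 °C
Reagents that add atoms: benzyl bromide, BrCc1ccccc1
Why: Williamson etherification of the phenoxide installs a benzyl group that survives diazo, carbene, alkoxide and hydride chemistry; no stereocentre is involved.

**Step 2**
Reactants: 2 4-(benzyloxy)-3,5-dimethoxybenzaldehyde
Product: 3 [4-(benzyloxy)-3,5-dimethoxyphenyl]methanol
Conditions: NaBH4, MeOH/THF, 0 °C
Reagents that add atoms: none
Why: Borohydride reduction of the aryl aldehyde gives the benzylic alcohol cleanly, the ethers being inert.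

**Step 3**
Reactants: 4 acetovanillone (1-(4-hydroxy-3-methoxyphenyl)ethan-1-one)
Product: 5 5-iodoacetovanillone (1-(4-hydroxy-3-iodo-5-methoxyphenyl)ethan-1-one)
Conditions: NIS (1.05 equiv), TsOH·H2O (10 mol%), MeCN, rt
Reagents that add atoms: N-iodosuccinimide, O=C1CCC(=O)N1I
Why: Electrophilic aromatic iodination is directed by the phenol to its only free ortho position, the para position being blocked by the acetyl group.

**Step 4**
Reactants: 5 5-iodoacetovanillone; 3 [4-(benzyloxy)-3,5-dimethoxyphenyl]methanol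
Product: 6 1-[4-{[4-(benzyloxy)-3,5-dimethoxyphenyl]methoxy}-3-iodo-5-methoxyphenyl]ethan-1-one
Conditions: PPh3, DIAD, THF, 0 °C to rt
Reagents that add atoms: none
Why: Mitsunobu etherification joins the acidic phenol (pKa about 8) to the primary benzylic alcohol under neutral conditions that spare the aryl iodide, the ketone and the acid-labile electron-rich benzyl ether being formed.

**Step 5**
Reactants: 6 aryl iodide from step 4; 7 ethyl diazoacetate
Product: 8 ethyl 2-[5-acetyl-2-{[4-(benzyloxy)-3,5-dimethoxyphenyl]methoxy}-3-methoxyphenyl]-2-diazoacetate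
Conditions: Pd(PPh3)4 (5 mol%), Ag2CO3 (0.5 equiv), Et3N (1.3 equiv), toluene, rt
Reagents that add atoms: none
Why: Palladium-catalysed cross-coupling of an aryl iodide with a diazoacetate (C–H arylation of the diazo carbon with retention of the diazo group) runs at room temperature, below the temperature at which zerovalent palladium decomposes the diazo ester, and tolerates the aryl ketone.

**Step 6**
Reactants: 8 aryl diazoacetate from step 5
Product: 9 ethyl (2S,3R)-5-acetyl-2-[4-(benzyloxy)-3,5-dimethoxyphenyl]-7-methoxy-2,3-dihydro-1-benzofuran-3-carboxylate (cis)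
Conditions: Rh2(R-PTTL)4 [dirhodium tetrakis(N-phthaloyl-(R)-tert-leucinate)] (1 mol%), toluene, 4 Å MS, −78 °C
Reagents that add atoms: none
Why: Enantioselective intramolecular 1,5 C–H insertion of the donor/acceptor metal carbene into the doubly activated (benzylic, α-oxy) methylene closes ring B; the chiral dirhodium tetracarboxylate selects one enantiotopic benzylic hydrogen and one carbene face, setting C2 (S) and C3 (R) together with kinetic cis selectivity.

**Step 7**
Reactants: 9 cis ester from step 6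
Product: 10 ethyl (2S,3S)-5-acetyl-2-[4-(benzyloxy)-3,5-dimethoxyphenyl]-7-methoxy-2,3-dihydro-1-benzofuran-3-carboxylate (trans)
Conditions: NaOEt (0.2 equiv), EtOH/THF, 0 °C to rt; AcOH quench
Reagents that add atoms: none
Why: Thermodynamic epimerisation by reversible deprotonation at C3 gives the more stable trans isomer (C3 R to S), while C2 is untouched because expulsion of the ring aryloxide (the reverse of a 5-endo-trig closure) is stereoelectronically disfavoured.

**Step 8**
Reactants: 10 trans ester from step 7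
Product: 11 1-[(2S,3R)-2-[4-(benzyloxy)-3,5-dimethoxyphenyl]-3-(hydroxymethyl)-7-methoxy-2,3-dihydro-1-benzofuran-5-yl]ethan-1-ol (both carbinol epimers)
Conditions: LiAlH4, THF, 0 °C
Reagents that add atoms: none
Why: Exhaustive hydride reduction converts the ester into the C3 hydroxymethyl group without touching C2 or C3 (the C3 descriptor changes from S to R only through CIP priorities), and the unavoidable ketone reduction creates a carbinol centre that is erased in step 9.

**Step 9**
Reactants: 11 diol from step 8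
Product: 12 1-[(2S,3R)-2-[4-(benzyloxy)-3,5-dimethoxyphenyl]-3-(hydroxymethyl)-7-methoxy-2,3-dihydro-1-benzofuran-5-yl]ethan-1-one
Conditions: activated MnO2 (15 equiv), CH2Cl2, rt
Reagents that add atoms: none
Why: Chemoselective MnO2 oxidation of the benzylic secondary alcohol restores the aryl ketone while the non-activated primary alcohol is left alone.

**Step 10**
Reactants: 12 keto alcohol from step 9
Product: 13 1-[(2S,3R)-2-(4-hydroxy-3,5-dimethoxyphenyl)-3-(hydroxymethyl)-7-methoxy-2,3-dihydro-1-benzofuran-5-yl]ethan-1-one (target, CNP0167808.1)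
Conditions: H2 (1 atm), Pd/C (10 wt% Pd on carbon), EtOAc, rt, stopped after 1 equiv H2
Reagents that add atoms: none
Why: Catalytic hydrogenolysis of the aryl benzyl ether is much faster under neutral conditions at 1 atm than reduction of the electron-rich aryl ketone or cleavage of the cyclic benzylic C2–O bond, so the free phenol is released without touching the stereocentres.

**Compound list**
1 | syringaldehyde (4-hydroxy-3,5-dimethoxybenzaldehyde) | COc1cc(C=O)cc(OC)c1O | starting material
2 | 4-(benzyloxy)-3,5-dimethoxybenzaldehyde | COc1cc(C=O)cc(OC)c1OCc1ccccc1 | intermediate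
3 | [4-(benzyloxy)-3,5-dimethoxyphenyl]methanol | COc1cc(CO)cc(OC)c1OCc1ccccc1 | intermediate
4 | acetovanillone (1-(4-hydroxy-3-methoxyphenyl)ethan-1-one) | CC(=O)c1ccc(O)c(OC)c1 | starting material
5 | 1-(4-hydroxy-3-iodo-5-methoxyphenyl)ethan-1-one | CC(=O)c1cc(I)c(O)c(OC)c1 | intermediate
6 | 1-[4-{[4-(benzyloxy)-3,5-dimethoxyphenyl]methoxy}-3-iodo-5-methoxyphenyl]ethan-1-one | CC(=O)c1cc(I)c(OCc2cc(OC)c(OCc3ccccc3)c(OC)c2)c(OC)c1 | intermediate
7 | ethyl diazoacetate | CCOC(=O)C=[N+]=[N-] | starting material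
8 | ethyl 2-[5-acetyl-2-{[4-(benzyloxy)-3,5-dimethoxyphenyl]methoxy}-3-methoxyphenyl]-2-diazoacetate | CCOC(=O)C(=[N+]=[N-])c1cc(C(C)=O)cc(OC)c1OCc1cc(OC)c(OCc2ccccc2)c(OC)c1 | intermediate
9 | ethyl (2S,3R)-5-acetyl-2-[4-(benzyloxy)-3,5-dimethoxyphenyl]-7-methoxy-2,3-dihydro-1-benzofuran-3-carboxylate (cis) | COc1cc([C@H]2Oc3c(OC)cc(C(C)=O)cc3[C@H]2C(=O)OCC)cc(OC)c1OCc1ccccc1 | intermediate
10 | ethyl (2S,3S)-5-acetyl-2-[4-(benzyloxy)-3,5-dimethoxyphenyl]-7-methoxy-2,3-dihydro-1-benzofuran-3-carboxylate (trans) | COc1cc([C@H]2Oc3c(OC)cc(C(C)=O)cc3[C@@H]2C(=O)OCC)cc(OC)c1OCc1ccccc1 | intermediate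
11 | 1-[(2S,3R)-2-[4-(benzyloxy)-3,5-dimethoxyphenyl]-3-(hydroxymethyl)-7-methoxy-2,3-dihydro-1-benzofuran-5-yl]ethan-1-ol (carbinol epimers) | COc1cc([C@H]2Oc3c(OC)cc(C(C)O)cc3[C@@H]2CO)cc(OC)c1OCc1ccccc1 | intermediate
12 | 1-[(2S,3R)-2-[4-(benzyloxy)-3,5-dimethoxyphenyl]-3-(hydroxymethyl)-7-methoxy-2,3-dihydro-1-benzofuran-5-yl]ethan-1-one | COc1cc([C@H]2Oc3c(OC)cc(C(C)=O)cc3[C@@H]2CO)cc(OC)c1OCc1ccccc1 | intermediate
13 | 1-[(2S,3R)-2-(4-hydroxy-3,5-dimethoxyphenyl)-3-(hydroxymethyl)-7-methoxy-2,3-dihydro-1-benzofuran-5-yl]ethan-1-one | COc1cc([C@H]2Oc3c(OC)cc(C(C)=O)cc3[C@@H]2CO)cc(OC)c1O | target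

**Step count**
Total: 10 steps. Longest linear sequence: 9 steps (1 → 2 → 3 → 6 → 8 → 9 → 10 → 11 → 12 → 13).

**Three steps most likely to fail**

Step 5 is the first risk. The iodide sits next to a bulky benzyloxy group, and palladium can decompose the diazo product, so yields may be low. The fallback sets out from 6 and comes back at 8. Negishi-type coupling of 6 with the Reformatsky reagent BrZnCH2CO2Et (Pd(dba)2 as the zerovalent palladium source, XPhos, THF, rt; the ketone is tolerated) gives ethyl 2-[5-acetyl-2-{[4-(benzyloxy)-3,5-dimethoxyphenyl]methoxy}-3-methoxyphenyl]acetate F1. Regitz diazo transfer onto the arylacetate methylene of F1 (4-acetamidobenzenesulfonyl azide, DBU, MeCN, 0 °C to rt; the methyl ketone is not acidic enough to react) then returns to 8.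

Step 6 is the key risk. The enantioselectivity on this very electron-rich trialkoxybenzyl ether and acetyl-bearing carbene is untested, and the sense of induction rests on analogy. The fallback sets out from 6 and comes back at 11. It replaces catalyst control by a lactamide auxiliary matched with a prolinate catalyst, which gives the trans ring directly and bypasses steps 6 and 7.
- Commercial (S)-2-hydroxy-N,N-dimethylpropanamide is acylated with bromoacetyl bromide (NaHCO3, MeCN, 0 °C) to (2S)-1-(dimethylamino)-1-oxopropan-2-yl 2-bromoacetate F2.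
- N,N'-Ditosylhydrazine and DBU (THF, 0 °C) convert F2 into (2S)-1-(dimethylamino)-1-oxopropan-2-yl 2-diazoacetate F3.
- Coupling of F3 with 6 under the step 5 conditions gives (2S)-1-(dimethylamino)-1-oxopropan-2-yl 2-[5-acetyl-2-{[4-(benzyloxy)-3,5-dimethoxyphenyl]methoxy}-3-methoxyphenyl]-2-diazoacetate F4.
- The matched enantiomer of Rh2(DOSP)4 [dirhodium tetrakis(N-(4-dodecylphenylsulfonyl)prolinate)] (1 mol%, CH2Cl2, −40 °C to rt) effects C–H insertion with double stereodifferentiation to give (2S)-1-(dimethylamino)-1-oxopropan-2-yl (2S,3S)-5-acetyl-2-[4-(benzyloxy)-3,5-dimethoxyphenyl]-7-methoxy-2,3-dihydro-1-benzofuran-3-carboxylate F5. The choice of the (S)-auxiliary for the (2S,3S) series is from memory of related syntheses; the minor stereoisomers are diastereomers and are removed by chromatography.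
- LiBH4 (THF/MeOH, 0 °C to rt) reduces the ester and the ketone of F5, releases the auxiliary alcohol and delivers 11.

Step 7 is the third risk. The 4-acetyl-2-methoxyphenoxide is a good leaving group, so alkoxide could open the ring (eroding C2), and the methyl ketone can undergo aldol side reactions. The fallback sets out from 9 and comes back at 12. It moves the epimerisation to the aldehyde oxidation level, where a trace of amine base suffices.
- LiAlH4 (THF, 0 °C) reduces 9 to 1-[(2S,3S)-2-[4-(benzyloxy)-3,5-dimethoxyphenyl]-3-(hydroxymethyl)-7-methoxy-2,3-dihydro-1-benzofuran-5-yl]ethan-1-ol F6 (cis).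
- Dess–Martin periodinane (CH2Cl2, NaHCO3, 0 °C) oxidises both alcohols to (2S,3R)-5-acetyl-2-[4-(benzyloxy)-3,5-dimethoxyphenyl]-7-methoxy-2,3-dihydro-1-benzofuran-3-carbaldehyde F7 (cis).
- DBU (5 mol%, CH2Cl2, rt) equilibrates F7 to (2S,3S)-5-acetyl-2-[4-(benzyloxy)-3,5-dimethoxyphenyl]-7-methoxy-2,3-dihydro-1-benzofuran-3-carbaldehyde F8 (trans).
- NaBH4 (0.3 equiv, EtOH/CH2Cl2, −78 °C) reduces the aldehyde of F8 selectively over the aryl ketone and gives 12.

**Further compounds**
F1 | step 5 | ethyl 2-[5-acetyl-2-{[4-(benzyloxy)-3,5-dimethoxyphenyl]methoxy}-3-methoxyphenyl]acetate | CCOC(=O)Cc1cc(C(C)=O)cc(OC)c1OCc1cc(OC)c(OCc2ccccc2)c(OC)c1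
F2 | step 6 | (2S)-1-(dimethylamino)-1-oxopropan-2-yl 2-bromoacetate | C[C@H](OC(=O)CBr)C(=O)N(C)C
F3 | step 6 | (2S)-1-(dimethylamino)-1-oxopropan-2-yl 2-diazoacetate | C[C@H](OC(=O)C=[N+]=[N-])C(=O)N(C)C
F4 | step 6 | (2S)-1-(dimethylamino)-1-oxopropan-2-yl 2-[5-acetyl-2-{[4-(benzyloxy)-3,5-dimethoxyphenyl]methoxy}-3-methoxyphenyl]-2-diazoacetate | C[C@H](OC(=O)C(=[N+]=[N-])c1cc(C(C)=O)cc(OC)c1OCc1cc(OC)c(OCc2ccccc2)c(OC)c1)C(=O)N(C)C
F5 | step 6 | (2S)-1-(dimethylamino)-1-oxopropan-2-yl (2S,3S)-5-acetyl-2-[4-(benzyloxy)-3,5-dimethoxyphenyl]-7-methoxy-2,3-dihydro-1-benzofuran-3-carboxylate | COc1cc([C@H]2Oc3c(OC)cc(C(C)=O)cc3[C@@H]2C(=O)O[C@@H](C)C(=O)N(C)C)cc(OC)c1OCc1ccccc1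
F6 | step 7 | 1-[(2S,3S)-2-[4-(benzyloxy)-3,5-dimethoxyphenyl]-3-(hydroxymethyl)-7-methoxy-2,3-dihydro-1-benzofuran-5-yl]ethan-1-ol (cis, carbinol epimers) | COc1cc([C@H]2Oc3c(OC)cc(C(C)O)cc3[C@H]2CO)cc(OC)c1OCc1ccccc1
F7 | step 7 | (2S,3R)-5-acetyl-2-[4-(benzyloxy)-3,5-dimethoxyphenyl]-7-methoxy-2,3-dihydro-1-benzofuran-3-carbaldehyde (cis) | COc1cc([C@H]2Oc3c(OC)cc(C(C)=O)cc3[C@H]2C=O)cc(OC)c1OCc1ccccc1
F8 | step 7 | (2S,3S)-5-acetyl-2-[4-(benzyloxy)-3,5-dimethoxyphenyl]-7-methoxy-2,3-dihydro-1-benzofuran-3-carbaldehyde (trans) | COc1cc([C@H]2Oc3c(OC)cc(C(C)=O)cc3[C@@H]2C=O)cc(OC)c1OCc1ccccc1
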